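Remark on the chemistry: the SMILES fixes R at C3 of the lactone, R at the side-chain carbinol and R at the mevalonate carbon; (R)-mevalonolactone, (R)-pent-4-en-2-ol and succinic anhydride are taken as purchasable.

## Structural features

The target is a 3,4-dihydroisocoumarin (isochroman-1-one): a δ-lactone ring (O2, C1, C8a, C4a, C4, C3) fused along C4a–C8a to a benzene ring that is a hydroquinone, with hydroxyls at C5 and C8 and hydrogens at C6 and C7. C3 (R) carries a five-carbon chain whose fourth carbon, C4' (R), is a secondary carbinol esterified by C1 of (R)-mevalonic acid; the tertiary 3-hydroxyl and the primary 5-hydroxyl of the acid are free. The three stereocentres are isolated from each other: C3 and C4' are 1,5-related across three methylenes and the quaternary mevalonate centre lies four atoms beyond C4', so none can be relayed from another and each has to be bought or set by a reagent. The benzene ring is 1,2,3,4-tetrasubstituted in the contiguous order O, C, C, O, and its phenols differ: 8-OH is hydrogen-bonded to the lactone carbonyl, 5-OH is a free, acylable phenol. Fragile points are the mevalonate ester (its free 5-hydroxyl can translactonise to mevalonolactone and expel the side-chain alcohol under acid or base), the β-hydroxy ester (retro-aldol, dehydration), the hydroquinone (oxidation in basic air) and the lactone. The real difficulty is the combination: a fully substituted hydroquinone must appear next to a labile diol ester, which rules out harsh phenol-ether cleavage at the end and makes a late acylation of the side-chain alcohol beside free phenols unselective. The key step exploits that C6 and C7 are unsubstituted and C5 and C8 oxygenated: C5–C6–C7–C8 with its two oxygens is the skeleton of succinic anhydride, and C4a–C8a is the C=C bond of an α,β-unsaturated δ-lactone, so the whole benzene ring can be built last on a finished, fully acylated lactone.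

## Logic of the disconnections

15 is traced through 14 and 13 to 10 and 12 by cutting C4a–C5 and C8–C8a. These two bonds join the lactone alkene carbons to a symmetrical four-carbon unit oxygenated at both ends, so cutting them removes the entire benzene ring and both phenols. The gain is a step from a bicyclic, tetrasubstituted hydroquinone to a monocyclic unsaturated lactone plus a diene made from a commodity anhydride, with no phenol protecting groups and no late acylation beside phenols. The forward step demands that the cis-disubstituted lactone alkene of 10 is a competent dienophile toward 12 without Lewis acid, that 13 opens and enolises to the arene, and that desilylation spares the mevalonate ester.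

12 is cut at its two O–Si bonds to 11; the forward step is a double enol silylation and must be run and handled dry.

10 is cut at the C3=C4 double bond of its lactone ring to the diene 9. The forward ring-closing metathesis must favour the six-membered ring over oligomers, and the ring enforces the Z geometry.

9 is cut at the acrylate acyl–oxygen bond to 8. The forward acylation meets only one free hydroxyl, which is why the mevalonate is already in place.

8 is cut at the bond between the carbinol carbon (future C3) and the allylic CH2 (future C4) to the aldehyde 7. This is where the C3 stereocentre is set; since the existing centres are five or more bonds away, the forward step must be fully reagent-controlled.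

7 is cut at the bond between the formyl carbon and the chain to the terminal alkene 6. The forward one-carbon homologation must be linear-selective and leave ester and silyl ethers alone.

6 is cut at the ester C–O bond to 4 and 5. This is the convergent join that brings in two of the three stereocentres from purchased compounds; the forward acylation must not eliminate the β-silyloxy group of 4.

4 is cut at its O–Si bonds and at the carboxyl–O5 bond (through 3 and 2) back to 1. The forward step must silylate faster than the opened salt relactonises.

## Other disconnections considered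

Alternative 1: The first route to come to mind cuts C4–C4a and the lactone O2–C1 bond. An ortho-lithiated 2,5-dialkoxybenzamide (sec-BuLi/TMEDA, then BF3·OEt2) would open the terminal epoxide A1 at its CH2 carbon, and acid lactonisation would give the protected isochromanone A2; desilylation, esterification with 4, hydrogenolysis and a final desilylation would follow. The chosen plan is preferred on structure and step economy. In this alternative the arene is bought with its oxygens, so both phenols must be masked and then unmasked next to an ester that translactonises. The organolithium step excludes the mevalonate ester, which forces a protect/deprotect cycle on C4'–OH and a late acylation. A1 itself still needs both carbinol centres to be built, and three classes of protecting group are carried.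

Alternative 2: A late single-atom edit cuts the C5–O bond. Oxygen would be inserted into the C5–H bond of the 5-deoxy lactone A3, either by Elbs persulfate oxidation (K2S2O8, aqueous NaOH) or by oxidation to the para-quinone with (KSO3)2NO and reduction. The chosen plan is preferred on mechanism: the phenol of A3 is an ortho-acyl phenol whose lone pair is tied up by conjugation and by the hydrogen bond to C1=O, so para-oxidation should be slow. The aqueous alkali of the Elbs reaction would also hydrolyse the lactone and the mevalonate ester. A3 would still have to be made by the aryl–epoxide chemistry of Alternative 1, so the edit adds a step without removing one.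

Alternative 3: Cutting the C3–H and C4–H bonds leads back to the isocoumarin A4. It would come from Sonogashira coupling of an ortho-iodobenzoate carrying the two phenol ethers with a terminal alkyne carrying the side-chain carbinol, followed by 6-endo cyclisation. Enantioselective hydrogenation of the C3=C4 enol-lactone bond would then give A5. The chosen plan is preferred because here C3 would be set last, by catalyst control, on a trisubstituted enol lactone conjugated to an electron-rich arene, a substrate class with a narrow basis for high selectivity. The cyclisation must also choose 6-endo over 5-exo, and the phenol-ether and late-acylation problems of Alternative 1 remain.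

Key step: step 8

## Route

Step 1
Reactants: 1 (R)-mevalonolactone [(4R)-4-hydroxy-4-methyloxan-2-one]
Product: 4 (R)-3-methyl-3,5-bis(triethylsilyloxy)pentanoic acid, via potassium mevalonate 2 (not isolated), via silyl ester 3 (not isolated)
Conditions: KOH (1.0 equiv), MeOH/H2O, rt, evaporate and dry; Et3SiCl (3.5 equiv), imidazole, DMAP (cat.), DMF, 0 to 40 °C; K2CO3 (cat.), MeOH/THF/H2O, 0 °C, then pH 5 buffer
Reagents that add atoms: potassium hydroxide ([K+].[OH-]); chlorotriethylsilane (CC[Si](Cl)(CC)CC)
Why: Hydroxide opens the δ-lactone to the carboxylate 2, exhaustive silylation traps the primary hydroxyl, the tertiary hydroxyl and the carboxylate as 3, and only the far more labile silyl ester is solvolysed to give 4 (lactone saponification, persilylation, selective silyl-ester cleavage); the quaternary centre is not touched and stays R.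

Step 2
Reactants: 4 (R)-3-methyl-3,5-bis(triethylsilyloxy)pentanoic acid; 5 (R)-pent-4-en-2-ol
Product: 6 (R)-pent-4-en-2-yl (R)-3-methyl-3,5-bis(triethylsilyloxy)pentanoate
Conditions: EDC·HCl, DMAP, CH2Cl2, 0 °C to rt
Reagents that add atoms: none
Why: Steglich esterification through the acylpyridinium; the C–O bond of 5 is not broken, so both centres are retained, and the silylated tertiary oxygen cannot lactonise or oligomerise.

Step 3
Reactants: 6 (R)-pent-4-en-2-yl (R)-3-methyl-3,5-bis(triethylsilyloxy)pentanoate
Product: 7 (R)-6-oxohexan-2-yl (R)-3-methyl-3,5-bis(triethylsilyloxy)pentanoate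
Conditions: Rh(acac)(CO)2 (1 mol %), BiPhePhos (2 mol %), CO/H2 (1:1, 10 bar), toluene, 70 °C
Reagents that add atoms: carbon monoxide ([C-]#[O+])
Why: Linear-selective rhodium-catalysed hydroformylation; the wide-bite-angle bisphosphite should place the formyl group on the terminal carbon, and ester and silyl ethers are inert to neutral syngas; no stereocentre is formed.

Step 4
Reactants: 7 (R)-6-oxohexan-2-yl (R)-3-methyl-3,5-bis(triethylsilyloxy)pentanoate
Product: 8 (2R,6R)-6-hydroxynon-8-en-2-yl (R)-3-methyl-3,5-bis(triethylsilyloxy)pentanoate
Conditions: (−)-Ipc2BOMe [from (+)-α-pinene], allylMgBr, Et2O, 0 °C to rt; then 7, Et2O, −78 °C; NaBO3·4H2O, THF/H2O, rt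
Reagents that add atoms: allylmagnesium bromide (C=CC[Mg]Br)
Why: Brown allylboration through a closed chair Zimmerman–Traxler transition state; the isopinocampheyl groups from (+)-α-pinene should direct allyl transfer to the Si face of an unbranched aliphatic aldehyde, setting C6 as R by reagent control (the C2 centre is too remote to interfere), and perborate oxidises the borinate under near-neutral conditions that spare the ester.

Step 5
Reactants: 8 (2R,6R)-6-hydroxynon-8-en-2-yl (R)-3-methyl-3,5-bis(triethylsilyloxy)pentanoate
Product: 9 (4R,8R)-8-{[(3R)-3-methyl-3,5-bis(triethylsilyloxy)pentanoyl]oxy}non-1-en-4-yl prop-2-enoate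
Conditions: acryloyl chloride, iPr2NEt, CH2Cl2, −20 to 0 °C
Reagents that add atoms: acryloyl chloride (C=CC(=O)Cl)
Why: O-acylation of the only free hydroxyl with an acid chloride and amine base; the carbinol C–O bond is not broken, so the configuration is retained.

Step 6
Reactants: 9 (4R,8R)-8-{[(3R)-3-methyl-3,5-bis(triethylsilyloxy)pentanoyl]oxy}non-1-en-4-yl prop-2-enoate
Product: 10 (R)-5-[(R)-6-oxo-3,6-dihydro-2H-pyran-2-yl]pentan-2-yl (R)-3-methyl-3,5-bis(triethylsilyloxy)pentanoate
Conditions: second-generation Grubbs catalyst RuCl2(=CHPh)(H2IMes)(PCy3) (5 mol %), CH2Cl2 (5 mM), 40 °C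
Reagents that add atoms: none
Why: Ring-closing metathesis of the acrylate with the terminal alkene closes the six-membered α,β-unsaturated lactone; loss of ethylene drives it, the ring enforces the Z alkene and dilution suppresses cross-metathesis.

Step 7
Reactants: 11 succinic anhydride
Product: 12 2,5-bis(trimethylsilyloxy)furan
Conditions: Me3SiCl, Et3N, ZnCl2 (cat.), MeCN, rt to 50 °C; distillation under argon
Reagents that add atoms: chlorotrimethylsilane (C[Si](C)(C)Cl)
Why: Soft double enolisation and O-silylation of the bis-enolisable anhydride gives the aromatic bis(silyl ketene acetal), the same reaction type that makes silyloxydienes from enones.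

Step 8
Reactants: 10 (R)-5-[(R)-6-oxo-3,6-dihydro-2H-pyran-2-yl]pentan-2-yl (R)-3-methyl-3,5-bis(triethylsilyloxy)pentanoate; 12 2,5-bis(trimethylsilyloxy)furan
Product: 15 (R)-5-[(R)-5,8-dihydroxy-1-oxoisochroman-3-yl]pentan-2-yl (R)-3,5-dihydroxy-3-methylpentanoate, via cycloadduct 13 (not isolated), via bis(triethylsilyl) ether 14 (not isolated)
Conditions: 12 (4 equiv), toluene, 110 °C, sealed tube, argon; then THF, HF·pyridine, pyridine, 0 °C to rt
Reagents that add atoms: none
Why: A normal-electron-demand Diels–Alder reaction joins C2/C5 of the very electron-rich furan 12 (HOMO raised by three oxygen donors) to the C3=C4 enoate alkene of 10, forming the C8–C8a and C4a–C5 bonds in one suprafacial event and giving the 1,4-bis(silyloxy)-7-oxanorbornene 13. On protonation and fluoride attack each bridgehead silyl ketal collapses (cleavage of the C–O bridge, loss of the silyl groups and of the bridge oxygen as water) to the cyclohex-2-ene-1,4-dione, which is the keto tautomer of the hydroquinone and enolises irreversibly to the arene of 14; the same HF·pyridine then cleaves both triethylsilyl ethers to 15. The closest known reaction type is the cycloaddition–aromatisation of 2,5-bis(trimethylsilyloxy)furans with acrylate, maleate and quinone dienophiles to gentisate-type hydroquinones, together with the thermal Diels–Alder reactivity of 5,6-dihydropyran-2-ones toward oxygenated dienes. The only ring closed is the benzene ring, by intermolecular [4+2] cycloaddition onto the preformed lactone. No new stereocentre survives: the four sp3 centres of 13 are erased on aromatisation, so endo/exo and facial selectivity are irrelevant, and C3, C4' and the mevalonate centre are spectators that are neither enolisable nor cleaved. Regiochemistry cannot arise because 12 is C2v-symmetric. The step needs cycloaddition across C2/C5 and not Michael-type attack through C3 of 12, which the absence of any Lewis acid and the non-polar solvent should secure, and it needs the lactone alkene to be the only electron-poor π bond, which it is. Pyridine-buffered HF·pyridine keeps the medium near neutral so that the liberated 5-hydroxyl should not translactonise onto the mevalonate ester.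

## Compound list

1 | (R)-mevalonolactone, (4R)-4-hydroxy-4-methyloxan-2-one | O=C1C[C@](C)(O)CCO1 | starting material
2 | potassium (R)-3,5-dihydroxy-3-methylpentanoate (potassium mevalonate) | [K+].[O-]C(=O)C[C@](C)(O)CCO | intermediate (not isolated)
3 | triethylsilyl (R)-3-methyl-3,5-bis(triethylsilyloxy)pentanoate | CC[Si](CC)(CC)OC(=O)C[C@](C)(O[Si](CC)(CC)CC)CCO[Si](CC)(CC)CC | intermediate (not isolated)
4 | (R)-3-methyl-3,5-bis(triethylsilyloxy)pentanoic acid | OC(=O)C[C@](C)(O[Si](CC)(CC)CC)CCO[Si](CC)(CC)CC | intermediate
5 | (R)-pent-4-en-2-ol | C[C@H](CC=C)O | starting material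
6 | (R)-pent-4-en-2-yl (R)-3-methyl-3,5-bis(triethylsilyloxy)pentanoate | C[C@H](CC=C)OC(=O)C[C@](C)(O[Si](CC)(CC)CC)CCO[Si](CC)(CC)CC | intermediate
7 | (R)-6-oxohexan-2-yl (R)-3-methyl-3,5-bis(triethylsilyloxy)pentanoate | C[C@H](CCCC=O)OC(=O)C[C@](C)(O[Si](CC)(CC)CC)CCO[Si](CC)(CC)CC | intermediate
8 | (2R,6R)-6-hydroxynon-8-en-2-yl (R)-3-methyl-3,5-bis(triethylsilyloxy)pentanoate | C[C@H](CCC[C@@H](O)CC=C)OC(=O)C[C@](C)(O[Si](CC)(CC)CC)CCO[Si](CC)(CC)CC | intermediate
9 | (4R,8R)-8-{[(3R)-3-methyl-3,5-bis(triethylsilyloxy)pentanoyl]oxy}non-1-en-4-yl prop-2-enoate | C[C@H](CCC[C@@H](OC(=O)C=C)CC=C)OC(=O)C[C@](C)(O[Si](CC)(CC)CC)CCO[Si](CC)(CC)CC | intermediate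
10 | (R)-5-[(R)-6-oxo-3,6-dihydro-2H-pyran-2-yl]pentan-2-yl (R)-3-methyl-3,5-bis(triethylsilyloxy)pentanoate | C[C@H](CCC[C@@H]1CC=CC(=O)O1)OC(=O)C[C@](C)(O[Si](CC)(CC)CC)CCO[Si](CC)(CC)CC | intermediate
11 | succinic anhydride | O=C1CCC(=O)O1 | starting material
12 | 2,5-bis(trimethylsilyloxy)furan | C[Si](C)(C)Oc1ccc(O[Si](C)(C)C)o1 | intermediate
13 | Diels–Alder adduct: 5,8-epoxy-5,8-bis(trimethylsilyloxy)-4a,5,8,8a-tetrahydroisochroman-1-one carrying the side chain of 10 (diastereomers at C4a, C5, C8, C8a) | C[C@H](CCC[C@@H]1CC2C(C(=O)O1)C3(O[Si](C)(C)C)C=CC2(O[Si](C)(C)C)O3)OC(=O)C[C@](C)(O[Si](CC)(CC)CC)CCO[Si](CC)(CC)CC | intermediate (not isolated)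
14 | (R)-5-[(R)-5,8-dihydroxy-1-oxoisochroman-3-yl]pentan-2-yl (R)-3-methyl-3,5-bis(triethylsilyloxy)pentanoate | C[C@H](CCC[C@@H]1Cc2c(O)ccc(O)c2C(=O)O1)OC(=O)C[C@](C)(O[Si](CC)(CC)CC)CCO[Si](CC)(CC)CC | intermediate (not isolated)
15 | (R)-5-[(R)-5,8-dihydroxy-1-oxoisochroman-3-yl]pentan-2-yl (R)-3,5-dihydroxy-3-methylpentanoate | C[C@H](CCC[C@@H]1Cc2c(O)ccc(O)c2C(=O)O1)OC(=O)C[C@](C)(O)CCO | target

## Step count and risk

Total step count: 8. Longest linear sequence: 7 (steps 1, 2, 3, 4, 5, 6 and 8); step 7 is a one-step branch.

Least certain steps:

Step 8 (key step). The most likely failure is a cycloaddition that is too slow: the dienophile is a β-alkyl, cis-disubstituted enoate, less activated than the acrylate-type partners for which the diene is known, so thermal decay or oligomerisation of 12 may outrun product formation. A competing Michael-type attack through C3 of the ketene acetal would give a succinate adduct and not the arene. In the second stage, translactonisation of the freed mevalonate diol ester onto itself is possible if the medium drifts acidic.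

The fallback sets out from 7 and comes back at 15, and makes the aryl–C4 bond from a purchased arene. Methylenation of 7 with dimethylsulfonium methylide (Me3S+ I−, KN(SiMe3)2, THF, −10 °C; Corey–Chaykovsky) would give (2R)-5-(oxiran-2-yl)pentan-2-yl (R)-3-methyl-3,5-bis(triethylsilyloxy)pentanoate F1 as both epoxide epimers. Hydrolytic kinetic resolution with (R,R)-(salen)Co(OAc) (trivalent cobalt, 0.5 mol %) and 0.55 equiv of water should leave the (R)-oxirane epimer F2, the other epimer being removed as its diol. A carboxylate-directed ortho C–H alkylation of purchased 2,5-dimethoxybenzoic acid F3 with F2 (Pd(OAc)2, N-acetyl-tert-leucine, KOAc, (CF3)2CHOH, 75 °C) opens the epoxide at its CH2 carbon and lactonises in the same flask to the 5,8-dimethoxy lactone F4, with the epoxide configuration kept at C3. HF·pyridine would then remove the silyl ethers to give the 5,8-dimethoxy diol F5. (NH4)2Ce(NO3)6 (tetravalent cerium) in MeCN/H2O at 0 °C would demethylate it oxidatively to the quinone F6, and Na2S2O4 in EtOAc/H2O would reduce F6 to 15.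

Step 1. The opened salt may relactonise during silylation, because a silyl ester is an acyl donor toward the still free 5-hydroxyl, and silylation of the hindered tertiary hydroxyl may stay incomplete. The fallback sets out from 1 and comes back at 4, fixing the carboxyl as a benzyl ester before silylation. KOH, then benzyl bromide in DMF, would give benzyl (R)-3,5-dihydroxy-3-methylpentanoate F7; Et3SiOTf and 2,6-lutidine in CH2Cl2 (−78 to 0 °C) would give benzyl (R)-3-methyl-3,5-bis(triethylsilyloxy)pentanoate F8; hydrogenolysis (H2, Pd/C, EtOAc) would give 4.

Step 4. Facial selectivity may be insufficient in a purely reagent-controlled addition to an unbranched aldehyde, and the C6 epimer would be hard to remove because the centres are remote; partial ester cleavage during the oxidative work-up is a second risk. The fallback sets out from 7 and comes back at 8, setting the centre by kinetic resolution and not by allyl transfer. 7 would be converted into the epoxide mixture F1 and resolved to the (R)-oxirane F2 exactly as described under step 8; opening of F2 at its CH2 carbon with vinylmagnesium bromide and CuI (10 mol %) in THF at −40 °C would give 8 with the carbinol configuration already fixed.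

Step 3. Branched hydroformylation, alkene isomerisation away from the terminus or hydrogenation may lower the share of the linear aldehyde, and the homoallylic ester carbonyl could direct rhodium to the internal carbon. The fallback sets out from 4 and comes back at 7, buying the extra carbon and replacing carbonylation with oxidation-state changes. 4 would be esterified (EDC·HCl, DMAP) with purchased (R)-hex-5-en-2-ol F9 to give (R)-hex-5-en-2-yl (R)-3-methyl-3,5-bis(triethylsilyloxy)pentanoate F10. Hydroboration with 9-BBN and oxidation with NaBO3·4H2O would give (R)-6-hydroxyhexan-2-yl (R)-3-methyl-3,5-bis(triethylsilyloxy)pentanoate F11, and Dess–Martin periodinane would give 7.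

Step 2. Activation of the neopentyl-type, β-silyloxy acid may be slow enough for N-acylurea formation, or may lead to E1cB loss of triethylsilanol from the acylpyridinium. The fallback sets out from 4 and comes back at 6, forming the alkyl–oxygen bond instead of the acyl–oxygen bond. A Mitsunobu reaction of 4 with purchased (S)-pent-4-en-2-ol F12 (PPh3, DIAD, THF, 0 °C) uses the carboxylate as nucleophile and should give 6 with inversion at the carbinol.

## Further compounds

F1 | step 8 | (2R)-5-(oxiran-2-yl)pentan-2-yl (R)-3-methyl-3,5-bis(triethylsilyloxy)pentanoate, both oxirane epimers | C[C@H](CCCC1CO1)OC(=O)C[C@](C)(O[Si](CC)(CC)CC)CCO[Si](CC)(CC)CC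
F2 | step 8 | (R)-5-[(R)-oxiran-2-yl]pentan-2-yl (R)-3-methyl-3,5-bis(triethylsilyloxy)pentanoate | C[C@H](CCC[C@@H]1CO1)OC(=O)C[C@](C)(O[Si](CC)(CC)CC)CCO[Si](CC)(CC)CC
F3 | step 8 | 2,5-dimethoxybenzoic acid | COc1ccc(OC)c(C(=O)O)c1
F4 | step 8 | (R)-5-[(R)-5,8-dimethoxy-1-oxoisochroman-3-yl]pentan-2-yl (R)-3-methyl-3,5-bis(triethylsilyloxy)pentanoate | C[C@H](CCC[C@@H]1Cc2c(OC)ccc(OC)c2C(=O)O1)OC(=O)C[C@](C)(O[Si](CC)(CC)CC)CCO[Si](CC)(CC)CC
F5 | step 8 | (R)-5-[(R)-5,8-dimethoxy-1-oxoisochroman-3-yl]pentan-2-yl (R)-3,5-dihydroxy-3-methylpentanoate | C[C@H](CCC[C@@H]1Cc2c(OC)ccc(OC)c2C(=O)O1)OC(=O)C[C@](C)(O)CCO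
F6 | step 8 | (R)-5-[(R)-1,5,8-trioxo-3,4,5,8-tetrahydro-1H-isochromen-3-yl]pentan-2-yl (R)-3,5-dihydroxy-3-methylpentanoate | C[C@H](CCC[C@@H]1CC2=C(C(=O)O1)C(=O)C=CC2=O)OC(=O)C[C@](C)(O)CCO
F7 | step 1 | benzyl (R)-3,5-dihydroxy-3-methylpentanoate | O=C(OCc1ccccc1)C[C@](C)(O)CCO
F8 | step 1 | benzyl (R)-3-methyl-3,5-bis(triethylsilyloxy)pentanoate | O=C(OCc1ccccc1)C[C@](C)(O[Si](CC)(CC)CC)CCO[Si](CC)(CC)CC
F9 | step 3 | (R)-hex-5-en-2-ol | C[C@H](CCC=C)O
F10 | step 3 | (R)-hex-5-en-2-yl (R)-3-methyl-3,5-bis(triethylsilyloxy)pentanoate | C[C@H](CCC=C)OC(=O)C[C@](C)(O[Si](CC)(CC)CC)CCO[Si](CC)(CC)CC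
F11 | step 3 | (R)-6-hydroxyhexan-2-yl (R)-3-methyl-3,5-bis(triethylsilyloxy)pentanoate | C[C@H](CCCCO)OC(=O)C[C@](C)(O[Si](CC)(CC)CC)CCO[Si](CC)(CC)CC
F12 | step 2 | (S)-pent-4-en-2-ol | C[C@@H](CC=C)O
A1 | alternative 1 | (R)-2-[(R)-4-(tert-butyldimethylsilyloxy)pentyl]oxirane | C[C@H](CCC[C@@H]1CO1)O[Si](C)(C)C(C)(C)C
A2 | alternative 1 | (R)-5,8-bis(benzyloxy)-3-[(R)-4-(tert-butyldimethylsilyloxy)pentyl]isochroman-1-one | C[C@H](CCC[C@@H]1Cc2c(OCc3ccccc3)ccc(OCc3ccccc3)c2C(=O)O1)O[Si](C)(C)C(C)(C)C
A3 | alternative 2 | (R)-5-[(R)-8-hydroxy-1-oxoisochroman-3-yl]pentan-2-yl (R)-3-methyl-3,5-bis(triethylsilyloxy)pentanoate | C[C@H](CCC[C@@H]1Cc2cccc(O)c2C(=O)O1)OC(=O)C[C@](C)(O[Si](CC)(CC)CC)CCO[Si](CC)(CC)CC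
A4 | alternative 3 | (R)-3-[4-(tert-butyldimethylsilyloxy)pentyl]-5,8-bis(methoxymethoxy)-1H-isochromen-1-one | C[C@H](CCCC1=Cc2c(OCOC)ccc(OCOC)c2C(=O)O1)O[Si](C)(C)C(C)(C)C
A5 | alternative 3 | (R)-3-[(R)-4-(tert-butyldimethylsilyloxy)pentyl]-5,8-bis(methoxymethoxy)isochroman-1-one | C[C@H](CCC[C@@H]1Cc2c(OCOC)ccc(OCOC)c2C(=O)O1)O[Si](C)(C)C(C)(C)C
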